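**Strategy**

The dihydropyran ring (ring C) is cut at O1–C2 and C3–C4: ring A, with O1 on C8a and the C4 methylene on C4a, is a latent ortho-quinone methide, and C2–C3 with the phenyl group is styrene. A catalytic asymmetric oxa-[4+2] cycloaddition closes this final ring, forms the C3–C4 and O1–C2 bonds and sets C2 in the very last operation. The precursor is the complete bibenzyl, with the quinone methide stored as an isopropylidene acetal (4H-1,3-benzodioxin) and the other phenol left free; it is assembled by a Wittig union of two phloroglucinol-derived halves followed by hydrogenation.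

Key step: step 7

Remark on the chemistry: 3,5-dimethoxy-4-methylphenol is taken as a purchasable building block, and because the sense of induction of the chiral acid in step 7 cannot be predicted with certainty, the catalyst antipode that delivers the (2S) product is to be fixed in a first analytical run (both antipodes are accessible).

Ring labels: ring A is the oxygenated benzo ring of the chroman, ring C the dihydropyran, ring D the pendant phenol ring.

**Route**

Step 1
Reactants: 1 2-hydroxy-4,6-dimethoxybenzaldehyde
Product: 3 2-hydroxy-3-(hydroxymethyl)-4,6-dimethoxybenzaldehyde, via benzodioxaborinine aldehyde 2 (not isolated)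
Conditions: PhB(OH)2, (CH2O)n, EtCO2H (cat.), toluene, reflux (Dean-Stark); then propane-1,3-diol, THF, rt
Reagents that add atoms: paraformaldehyde (as formaldehyde), C=O
Why: Boronic acid-templated ortho-hydroxymethylation, in which the aryloxyboronate delivers formaldehyde intramolecularly to the only free ortho carbon (C3), the cyclic boronate 2 blocks a second addition, and non-oxidative diol exchange frees the salicyl alcohol without touching the aldehyde.

Step 2
Reactants: 3 2-hydroxy-3-(hydroxymethyl)-4,6-dimethoxybenzaldehyde
Product: 4 5,7-dimethoxy-2,2-dimethyl-4H-1,3-benzodioxine-8-carbaldehyde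
Conditions: 2,2-dimethoxypropane, PPTS (cat.), acetone, rt
Reagents that add atoms: 2,2-dimethoxypropane, COC(C)(C)OC
Why: Acid-catalysed acetal exchange (isopropylidene protection of a salicyl alcohol) ties the phenol and the benzylic alcohol into a base-stable benzodioxin that keeps the aldehyde electrophilic for the Wittig step and later serves as the quinone methide reservoir.

Step 3
Reactants: 5 3,5-dimethoxy-4-methylphenol
Product: 6 6-hydroxy-2,4-dimethoxy-3-methylbenzaldehyde
Conditions: MgCl2, Et3N, (CH2O)n, MeCN, reflux; aq. HCl work-up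
Reagents that add atoms: paraformaldehyde (as formaldehyde), C=O
Why: Magnesium phenoxide-directed ortho-formylation (Casnati-Skattebøl) is ortho-specific, the two ortho positions are equivalent and the para position is blocked by the methyl group, so a single aldehyde should result.

Step 4
Reactants: 6 6-hydroxy-2,4-dimethoxy-3-methylbenzaldehyde
Product: 8 (6-hydroxy-2,4-dimethoxy-3-methylbenzyl)triphenylphosphonium bromide, via salicyl alcohol 7 (not isolated)
Conditions: NaBH4, MeOH, 0 °C; extractive work-up; then PPh3·HBr, MeCN, reflux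
Reagents that add atoms: triphenylphosphine hydrobromide, [Br-].[PH+](c1ccccc1)(c1ccccc1)c1ccccc1
Why: Borohydride reduction gives the labile electron-rich salicyl alcohol 7, which HBr ionises to the benzylic cation (protonated quinone methide) that triphenylphosphine captures, the standard preparation of 2-hydroxybenzyl Wittig salts.

Step 5
Reactants: 8 (6-hydroxy-2,4-dimethoxy-3-methylbenzyl)triphenylphosphonium bromide; 4 5,7-dimethoxy-2,2-dimethyl-4H-1,3-benzodioxine-8-carbaldehyde
Product: 9 2-[2-(5,7-dimethoxy-2,2-dimethyl-4H-1,3-benzodioxin-8-yl)ethenyl]-3,5-dimethoxy-4-methylphenol (E/Z mixture)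
Conditions: KOtBu (2.2 equiv), THF, 0 °C to reflux
Reagents that add atoms: none
Why: Wittig olefination of the phenoxide ylide with the non-enolisable, non-phenolic aldehyde builds the two-carbon bridge between rings A and D, and the alkene geometry is irrelevant because the double bond is saturated in the next step.

Step 6
Reactants: 9 2-[2-(5,7-dimethoxy-2,2-dimethyl-4H-1,3-benzodioxin-8-yl)ethenyl]-3,5-dimethoxy-4-methylphenol
Product: 10 2-[2-(5,7-dimethoxy-2,2-dimethyl-4H-1,3-benzodioxin-8-yl)ethyl]-3,5-dimethoxy-4-methylphenol
Conditions: H2 (1 atm), 10% Pd/C, Ph2S (cat.), EtOAc, rt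
Reagents that add atoms: none
Why: Heterogeneous hydrogenation of the stilbene, in which the sulfide-poisoned palladium catalyst should saturate the alkene without hydrogenolysing the benzylic C–O bond of the benzodioxin.

Step 7
Reactants: 10 2-[2-(5,7-dimethoxy-2,2-dimethyl-4H-1,3-benzodioxin-8-yl)ethyl]-3,5-dimethoxy-4-methylphenol; 11 styrene
Product: 13 2-{2-[(2S)-5,7-dimethoxy-2-phenyl-3,4-dihydro-2H-chromen-8-yl]ethyl}-3,5-dimethoxy-4-methylphenol, via ortho-quinone methide 12 (not isolated)
Conditions: styrene (10 equiv), chiral imidodiphosphorimidate Brønsted acid (IDPi built from two 3,3'-bis[3,5-bis(trifluoromethyl)phenyl]-BINOL units, N-triflyl groups on both phosphorus atoms; 5 mol%), CHCl3, -30 °C to rt, slow addition of 10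
Reagents that add atoms: none
Why: Proposed new method: the confined chiral acid ionises the acetal of 10 with loss of acetone to the hydrogen-bonded ortho-quinone methide 12, whose exocyclic methylene is attacked by the terminal carbon of styrene while the carbonyl oxygen closes onto the developing benzylic cation, an asynchronous inverse-electron-demand oxa-Diels-Alder reaction. The closest known reaction types are the chiral N-triflylphosphoramide-catalysed [4+2] cycloaddition of benzylic-aryl ortho-quinone methides with styrenes and the imidodiphosphorimidate-catalysed hetero-Diels-Alder and Prins reactions of styrenes with formaldehyde-derived cationic partners, where the styrene benzylic carbon is likewise the only stereocentre; new is their combination on an unsubstituted methylene quinone methide. Ring C closes in [4+2] mode with C3–C4 and O1–C2 formed together (in the stepwise limit, a 6-endo capture of the benzylic cation by the phenol oxygen). C2 is set under catalyst control, the chiral anion bound at the quinone methide oxygen exposing one enantiotopic face of styrene. Regioselectivity (2-phenyl, not 3-phenyl) follows from the matched polarity of the two partners, and the needed chemoselectivity over Friedel-Crafts attack by C6–H of ring A or the free C–H of ring D is secured by the double ortho flanking of those positions inside the confined pocket, by excess styrene and by slow release of 12 from the acetal.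

**Compound list**

1 | 2-hydroxy-4,6-dimethoxybenzaldehyde | O=Cc1c(O)cc(OC)cc1OC | starting material
2 | 5,7-dimethoxy-2-phenyl-4H-1,3,2-benzodioxaborinine-8-carbaldehyde | O=Cc1c2OB(c3ccccc3)OCc2c(OC)cc1OC | intermediate
3 | 2-hydroxy-3-(hydroxymethyl)-4,6-dimethoxybenzaldehyde | O=Cc1c(O)c(CO)c(OC)cc1OC | intermediate
4 | 5,7-dimethoxy-2,2-dimethyl-4H-1,3-benzodioxine-8-carbaldehyde | O=Cc1c2OC(C)(C)OCc2c(OC)cc1OC | intermediate
5 | 3,5-dimethoxy-4-methylphenol | Cc1c(OC)cc(O)cc1OC | starting material
6 | 6-hydroxy-2,4-dimethoxy-3-methylbenzaldehyde | O=Cc1c(O)cc(OC)c(C)c1OC | intermediate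
7 | 2-(hydroxymethyl)-3,5-dimethoxy-4-methylphenol | OCc1c(O)cc(OC)c(C)c1OC | intermediate
8 | (6-hydroxy-2,4-dimethoxy-3-methylbenzyl)triphenylphosphonium bromide | [Br-].Oc1cc(OC)c(C)c(OC)c1C[P+](c1ccccc1)(c1ccccc1)c1ccccc1 | intermediate
9 | 2-[2-(5,7-dimethoxy-2,2-dimethyl-4H-1,3-benzodioxin-8-yl)ethenyl]-3,5-dimethoxy-4-methylphenol (E/Z mixture) | COc1cc(O)c(C=Cc2c(OC)cc(OC)c3c2OC(C)(C)OC3)c(OC)c1C | intermediate
10 | 2-[2-(5,7-dimethoxy-2,2-dimethyl-4H-1,3-benzodioxin-8-yl)ethyl]-3,5-dimethoxy-4-methylphenol | COc1cc(O)c(CCc2c(OC)cc(OC)c3c2OC(C)(C)OC3)c(OC)c1C | intermediate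
11 | styrene | C=Cc1ccccc1 | starting material
12 | 2-[2-(6-hydroxy-2,4-dimethoxy-3-methylphenyl)ethyl]-3,5-dimethoxy-6-methylidenecyclohexa-2,4-dien-1-one | C=C1C(OC)=CC(OC)=C(CCc2c(O)cc(OC)c(C)c2OC)C1=O | intermediate
13 | 2-{2-[(2S)-5,7-dimethoxy-2-phenyl-3,4-dihydro-2H-chromen-8-yl]ethyl}-3,5-dimethoxy-4-methylphenol | COc1cc(O)c(CCc2c(OC)cc(OC)c3c2O[C@H](c2ccccc2)CC3)c(OC)c1C | target

**Step count and risk**

Total steps: 7. Longest linear sequence: 5 steps (steps 1, 2, 5, 6, 7; the branch through steps 3, 4, 5, 6, 7 is equally long).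

Steps most likely to fail:

1. Step 7. The unactivated styrene may be discriminated poorly on its two faces, or the quinone methide may be consumed by intermolecular arene alkylation before styrene reacts. The fallback sets out from 10 and returns at 13. The quinone methide is released with BF3·OEt2 in CH2Cl2 at -78 °C in the presence of 1-phenyl-1-(trimethylsilyloxy)ethene, a far stronger π-nucleophile than styrene or the arene positions. This known quinone methide/silyl enol ether [4+2] (Mukaiyama-Michael type) should give the silyl ketal 2-[2-[5,7-dimethoxy-2-phenyl-2-(trimethylsilyloxy)-3,4-dihydro-2H-chromen-8-yl]ethyl]-3,5-dimethoxy-4-methylphenol F1 (racemic, not isolated). Acidic work-up should hydrolyse it to the ketone 3-[2-hydroxy-3-[2-(6-hydroxy-2,4-dimethoxy-3-methylphenyl)ethyl]-4,6-dimethoxyphenyl]-1-phenylpropan-1-one F2. Noyori transfer hydrogenation with RuCl[(R,R)-TsDPEN](p-cymene) in HCO2H/Et3N should then give (1R)-3-[2-hydroxy-3-[2-(6-hydroxy-2,4-dimethoxy-3-methylphenyl)ethyl]-4,6-dimethoxyphenyl]-1-phenylpropan-1-ol F3. Mitsunobu cyclisation (PPh3, DIAD, THF, 0 °C) closes ring C through O1–C2 with inversion, the six-membered closure by the adjacent phenol being favoured over any reaction of the remote phenol, to give 13.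

2. Step 1. The templated hydroxymethylation may stall because the phenol is chelated to, and deactivated by, the ortho formyl group, or attack may leak to C5. The fallback sets out from 1 and returns at 3. An ortho-selective Mannich reaction with Eschenmoser's salt (CH2Cl2, rt) should give 3-[(dimethylamino)methyl]-2-hydroxy-4,6-dimethoxybenzaldehyde F4. Acetolysis in refluxing Ac2O should convert it into [2-(acetyloxy)-3-formyl-4,6-dimethoxyphenyl]methyl acetate F5. Saponification with LiOH in THF/H2O should then deliver 3.

3. Step 5. Addition of the bulky phenoxide ylide to the hindered, electron-rich aldehyde may be slow, so that the ylide decays by loss of triphenylphosphine. The fallback sets out from 4 and 5 and returns at 10, bypassing step 6. Methylenation of 4 with the small, reactive ylide from Ph3PCH3Br and KOtBu (THF, 0 °C) should give 8-ethenyl-5,7-dimethoxy-2,2-dimethyl-4H-1,3-benzodioxine F6. Mono-iodination of 5 (NIS, MeCN, 0 °C; the two ortho positions are equivalent, the para position is blocked) should give 2-iodo-3,5-dimethoxy-4-methylphenol F7. Anti-Markovnikov hydroboration of F6 with 9-BBN (THF) should form 9-[2-(5,7-dimethoxy-2,2-dimethyl-4H-1,3-benzodioxin-8-yl)ethyl]-9-borabicyclo[3.3.1]nonane F8 (not isolated). B-alkyl Suzuki-Miyaura coupling of F8 with F7 (PdCl2(dppf), aq. K3PO4, THF/DMF, 60 °C) should deliver 10 directly.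

**Further compounds**

F1 | step 7 | 2-[2-[5,7-dimethoxy-2-phenyl-2-(trimethylsilyloxy)-3,4-dihydro-2H-chromen-8-yl]ethyl]-3,5-dimethoxy-4-methylphenol (racemic) | COc1cc(O)c(CCc2c(OC)cc(OC)c3c2OC(O[Si](C)(C)C)(c2ccccc2)CC3)c(OC)c1C
F2 | step 7 | 3-[2-hydroxy-3-[2-(6-hydroxy-2,4-dimethoxy-3-methylphenyl)ethyl]-4,6-dimethoxyphenyl]-1-phenylpropan-1-one | O=C(CCc1c(O)c(CCc2c(O)cc(OC)c(C)c2OC)c(OC)cc1OC)c1ccccc1
F3 | step 7 | (1R)-3-[2-hydroxy-3-[2-(6-hydroxy-2,4-dimethoxy-3-methylphenyl)ethyl]-4,6-dimethoxyphenyl]-1-phenylpropan-1-ol | O[C@H](CCc1c(O)c(CCc2c(O)cc(OC)c(C)c2OC)c(OC)cc1OC)c1ccccc1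
F4 | step 1 | 3-[(dimethylamino)methyl]-2-hydroxy-4,6-dimethoxybenzaldehyde | O=Cc1c(O)c(CN(C)C)c(OC)cc1OC
F5 | step 1 | [2-(acetyloxy)-3-formyl-4,6-dimethoxyphenyl]methyl acetate | O=Cc1c(OC(C)=O)c(COC(C)=O)c(OC)cc1OC
F6 | step 5 | 8-ethenyl-5,7-dimethoxy-2,2-dimethyl-4H-1,3-benzodioxine | C=Cc1c(OC)cc(OC)c2c1OC(C)(C)OC2
F7 | step 5 | 2-iodo-3,5-dimethoxy-4-methylphenol | COc1cc(O)c(I)c(OC)c1C
F8 | step 5 | 9-[2-(5,7-dimethoxy-2,2-dimethyl-4H-1,3-benzodioxin-8-yl)ethyl]-9-borabicyclo[3.3.1]nonane | C(Cc1c(OC)cc(OC)c2c1OC(C)(C)OC2)B1C2CCCC1CCC2
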